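## Structural features

Septeremophilane E is an 11,12,13-trinoreremophilane: two six-membered carbocycles, ring A (C10, C1, C2, C3, C4, C5) and ring B (C5, C6, C7, C8, C9, C10), fused through the C5–C10 bond. O3 is esterified with (2E,4E,6R)-6-(hydroxymethyl)octa-2,4-dienoic acid (primed numbers below). Ring B is a diosphenol (C6=C7(OH)–C8=O) whose carbonyl is cross-conjugated through C9=C10 with the C1=C2 alkene of ring A, so only C3, C4 and C5 of the core are sp3. These three carbons are contiguous stereocentres with all substituents on one face: the acyloxy group at C3 (S), the methyl at C4 (R) and the methyl at the quaternary C5 (S). The fourth stereocentre, C6′, is isolated in the side chain. The fragile groups are the enolised α-diketone (oxidation, acylation at the enol oxygen), the C3 ester (C3–H is vinylogously acidic through the trienone), the (E,E)-dienoate and the primary alcohol. The real difficulty is the quaternary C5, wedged between the C4 stereocentre and the sp2 carbons C6 and C10, together with the two adjacent oxygenated carbons C7 and C8. The key step exploits that C5 bears a methyl group and is bonded to the sp2 carbon C10: a C5 methylene becomes, after hydrogen-atom transfer, a methyl-bearing tertiary radical, and an alkynoate at C10 traps it, closing ring A and leaving C9=C10 in place.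

## Logic of the disconnections

38 ⇒ 37 ⇒ 23 + 35. The C3–O acyl bond is cut after masking the enol and the primary hydroxyl. This is the most convergent cut and removes the side-chain stereocentre from the core synthesis. The forward step demands that C3–OH be the only free hydroxyl of 23 and that a hindered secondary allylic alcohol be acylated without touching C3–H.

23 ⇒ 22 ⇒ 21 ⇒ 20 ⇒ 19 ⇒ 18. No skeletal bond is cut down to 19; then C7–C8 is cut. Both carbons are carbonyl carbons in the target, so a reductive coupling of two aldehydes forms the bond with both oxygens in place, and oxidation then gives the diosphenol. The gain is the loss of ring B: 18 is monocyclic. The forward step demands the C8 aldehyde on the C5 side of C9=C10 and a ketyl that cyclises faster than it is reduced.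

18 ⇒ 17 ⇒ 16 ⇒ 15. These are functional-group changes only. The C7 acetal is opened while C8 is still an ester, because the dienoate tolerates acid, and both termini are then brought to the aldehyde level together.

15 ⇒ 14. C5–C10 is cut. This opens ring A and removes the quaternary stereocentre, leaving an acyclic chain with two stereocentres. The forward step demands Markovnikov hydrogen-atom transfer only at the isolated alkene, 6-exo-dig closure, facial selectivity at C5 under control of C3/C4, and the ester syn to C5 in the new enoate.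

14 ⇒ 12 + 13, and 12 ⇒ 11 ⇒ 10. The sp2–sp bond C1–C10 is cut, and the (Z)-iodoalkene is traced to a silylalkyne. The demand is retention of the Z geometry and tolerance of the propiolate.

10 ⇒ 8 + 9, and 8 ⇒ 6 (through 7) ⇒ 5. The C5–C6 bond is cut so that the two-carbon acetal arm arrives as a commercial zinc reagent on a 2-iodo-1-alkene, which itself comes from a terminal alkyne. This avoids any trisubstituted allylmetal whose geometry would have to be controlled.

5 ⇒ 2 + 3 (through 4), and 2 ⇒ 1. The C3–C4 bond is cut. C4 comes from 1 by chirality transfer and C3 from the anti selectivity of the addition. The forward step demands high anti selectivity with a sterically small ynal.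

35 ⇒ 34 ⇒ 31 + 32 (through 33), 31 ⇒ 30 ⇒ 29 ⇒ 28 ⇒ 26 (through 27) ⇒ 24 + 25. The C4′=C5′ alkene is cut (olefination), then the C–CH2OH bond next to the acyl group (auxiliary-controlled hydroxymethylation). The demand is that the α-branched aldehyde 31 does not epimerise.

## Other disconnections considered

Alternative 1: The cut removes C5–C10 and C3–C4 together, so both rings fall away and the bicyclic dienone A2 is traced to the acyclic, axially chiral vinylallene A1. The forward key step would be a thermal intramolecular Diels–Alder reaction of A1: the diene C10=C1–C2=C3 adds to the tethered (E)-C4=C5 alkene to give A2.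
- In favour: one step would form two C–C bonds, both rings and all three stereocentres. The suprafacial addition turns the (E)-alkene directly into the cis C4/C5 methyl pair. This is more secure than the facial selectivity on which the closure of 14 rests, and here the alternative is the better plan.
- Also better: A2 already has C8 as a ketone and C7 as a masked ketone, so ring B would need no later C–C bond formation or redox adjustment. The chosen route spends steps 10–14 on this.
- Against: A1 combines an epimerisable, base-sensitive allenyl ketone, a labile silyl dienol ether and an unactivated trisubstituted dienophile, so the cycloaddition would need heat that the allene may not survive. The C3 configuration depends on the silyloxy group lying outside on the diene with the methyls endo. The allene must be made as one axial enantiomer. The dithioketal must later be removed beside a triene.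
- Comparison: structurally A2 is further advanced than 15. Mechanistically a stereospecific pericyclic step is set against a substrate-controlled radical step. In step economy the alternative would probably be shorter after the key step and about equal before it. Its substrate is the less stable and the less certain to be preparable, which decided against it.

Alternative 2: The cut is C4–C5, tracing the dienone A4 to the phenol mesylate A3 (a creosol-derived ring B with a (Z)-alkenyl chain on C10). Forward, the phenoxide of A3 would attack through its para carbon C5 on the mesylate carbon C4 with inversion, closing ring A (6-exo-tet) and creating the quaternary centre by dearomatisation.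
- In favour: ring B arrives from a cheap arene with both oxygens at the final oxidation level, which is better than the five steps of the chosen route. The C4 configuration follows stereospecifically from inversion.
- Against: substitution at a secondary mesylate next to the allylic C3 ether must beat elimination, and aromaticity is lost in the step. The face of C5 that attacks decides the C4/C5 relationship, and only the conformation of a short tether controls it. This uncertainty is of the same kind and size as in the chosen key step (equal). The C9 bromine (a blocking group), the C7 methyl enol ether and the PMB ether must each be removed later, the methyl ether under conditions that threaten the C3 ester.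
- Comparison: both plans need a (Z)-alkene in the ring A tether (equal). The alternative is polar and stereospecific at C4, where the chosen plan uses chirality transfer (equal in reliability). The step count would be comparable once the extra deprotections are counted.

Alternative 3: The cut excises C7 (bonds C6–C7 and C7–C8), tracing the 7-bromo trienone A6 to the silyloxy diene A5 of a hydrindenone with a five-membered ring B. Forward, dibromocarbene would cyclopropanate the C6=C8 enol ether of A5 and the adduct would open with loss of bromide to give A6.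
- In favour: the stereotriad and C5 would be fixed early on a hydrindane, for which annulation methods are established. On the security of C5 the alternative is the better plan. The ring expansion would deliver the whole cross-conjugated chromophore with a handle on C7 in one step.
- Against: A5 is a silyloxycyclopentadiene, prone to dimerisation and hydrogen shifts, and it requires enolisation toward C6 only. The carbene must select one of three alkenes. Turning the C7–Br bond of A6 into C7–OH on a base-sensitive trienone needs further steps. An enantioselective route to the hydrindenone with the C3 oxygen and C1=C2 in place moves the stereochemical problem; it does not remove it.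
- Comparison: the chosen plan builds C5 late and acyclically, with fewer operations on sensitive polyenes. The alternative would be stronger only if the five-membered precursor were readily at hand.

Key step: step 9

Remarks on the chemistry, made before the steps:
- Eremophilane numbering is used for the core and primes for the side chain.
- Checked against the target, 14 must be (6S,7R) with a (4Z)-alkene (3S,4R in core numbering) and 15 must carry the ester on the C5 side of C9=C10 (2Z). The C5 descriptor is R in 15–20 and S from 21 on only because the ranking of C4 and C6 changes when C6 becomes sp2.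
- Correction: a 2-(2,2-dialkoxyethyl)crotylboron reagent that would give the anti C3/C4 pair needs its methyl trans to the CH2B group. Because the dialkoxyethyl group outranks CH2B, this geometry is (Z), not (E). It is hard to secure because both substituents on the central carbon are CH2 groups. The C3–C4 bond is therefore made by anti-selective propargylation and the arm is attached afterwards.
- Design change in the precursor: C7 is carried as a 1,3-dioxolane in place of a dimethyl acetal; the skeleton is unchanged.
- Assumption: 9 is used as its commercial THF solution, and the C7/C8 configuration of 19 is left open because both centres become sp2 in step 14.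

## Steps

Step 1
Reactants: 1 (S)-but-3-yn-2-ol
Product: 2 (S)-but-3-yn-2-yl methanesulfonate
Conditions: MsCl, Et3N, CH2Cl2, −78 → 0 °C
Reagents that add atoms: methanesulfonyl chloride, CS(=O)(=O)Cl
Why: O-Sulfonylation of a secondary propargylic alcohol; the C–O bond at the stereocentre is not broken, so the (S) configuration is kept.

Step 2
Reactants: 2 (S)-but-3-yn-2-yl methanesulfonate; 3 3-(trimethylsilyl)propynal
Product: 5 (3R,4R)-4-methyl-1-(trimethylsilyl)hexa-1,5-diyn-3-ol, via allenylzinc 4 (not isolated)
Conditions: Pd(OAc)2 (5 mol%), PPh3 (5 mol%), Et2Zn (3 equiv), THF, −78 → −20 °C; aq. NH4Cl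
Reagents that add atoms: none
Why: Marshall propargylation: zerovalent palladium displaces the mesylate anti (SN2′), transmetallation gives the axially chiral allenylzinc 4, and this adds to the aldehyde through a cyclic SE2′ transition state. Net inversion at the former carbinol carbon sets C4 (R), and the chair-like transition state with the aldehyde substituent equatorial gives the anti (3R) alcohol.

Step 3
Reactants: 5 (3R,4R)-4-methyl-1-(trimethylsilyl)hexa-1,5-diyn-3-ol
Product: 6 tert-butyl(dimethyl){[(3R,4R)-4-methyl-1-(trimethylsilyl)hexa-1,5-diyn-3-yl]oxy}silane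
Conditions: TBSCl, imidazole, DMF, rt
Reagents that add atoms: tert-butyldimethylsilyl chloride, CC(C)(C)[Si](C)(C)Cl
Why: Silyl ether formation at the only hydroxyl; the bulky TBS group is the C3 substituent that later steers the radical closure and it lasts until step 16.

Step 4
Reactants: 6 tert-butyl(dimethyl){[(3R,4R)-4-methyl-1-(trimethylsilyl)hexa-1,5-diyn-3-yl]oxy}silane
Product: 8 tert-butyl{[(3R,4S)-5-iodo-4-methyl-1-(trimethylsilyl)hex-5-en-1-yn-3-yl]oxy}dimethylsilane, via iodoalkenylborane 7 (not isolated)
Conditions: B-iodo-9-BBN, pentane, −20 → 0 °C; then AcOH, 0 °C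
Reagents that add atoms: 9-iodo-9-borabicyclo[3.3.1]nonane, IB1C2CCCC1CCC2
Why: Haloboration: B–I adds syn to the terminal alkyne only (boron on the terminal carbon, iodine on C5), the internal silylalkyne being inert, and protonolysis of the C–B bond gives the 2-iodo-1-alkene. The C4 descriptor changes to S only because iodine raises the rank of C5.

Step 5
Reactants: 8 tert-butyl{[(3R,4S)-5-iodo-4-methyl-1-(trimethylsilyl)hex-5-en-1-yn-3-yl]oxy}dimethylsilane; 9 (1,3-dioxolan-2-ylmethyl)zinc bromide
Product: 10 tert-butyl({(3R,4R)-5-[(1,3-dioxolan-2-yl)methyl]-4-methyl-1-(trimethylsilyl)hex-5-en-1-yn-3-yl}oxy)dimethylsilane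
Conditions: Pd(OAc)2 (5 mol%), SPhos (10 mol%), THF, 25 → 45 °C
Reagents that add atoms: none
Why: Negishi sp2–sp3 coupling of a 2-iodo-1-alkene with an alkylzinc halide forms C5–C6 and installs the C6–C7 arm with C7 masked; the bulky biarylphosphine favours reductive elimination over β-hydride and β-alkoxide elimination.

Step 6
Reactants: 10 tert-butyl({(3R,4R)-5-[(1,3-dioxolan-2-yl)methyl]-4-methyl-1-(trimethylsilyl)hex-5-en-1-yn-3-yl}oxy)dimethylsilane
Product: 11 tert-butyl({(3R,4R)-5-[(1,3-dioxolan-2-yl)methyl]-1-iodo-4-methylhex-5-en-1-yn-3-yl}oxy)dimethylsilane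
Conditions: N-iodosuccinimide, AgNO3 (10 mol%), DMF, 0 °C → rt, dark
Reagents that add atoms: N-iodosuccinimide, O=C1CCC(=O)N1I
Why: Silver-catalysed iododesilylation of an alkynylsilane; the silver acetylide is iodinated much faster than the hindered 1,1-disubstituted alkene reacts.

Step 7
Reactants: 11 tert-butyl({(3R,4R)-5-[(1,3-dioxolan-2-yl)methyl]-1-iodo-4-methylhex-5-en-1-yn-3-yl}oxy)dimethylsilane
Product: 12 tert-butyl({(1Z,3R,4R)-5-[(1,3-dioxolan-2-yl)methyl]-1-iodo-4-methylhexa-1,5-dien-3-yl}oxy)dimethylsilane
Conditions: 2-nitrobenzenesulfonyl hydrazide, Et3N, THF/i-PrOH (1:1), rt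
Reagents that add atoms: none
Why: Diimide made in the flask delivers two hydrogens syn to the iodoalkyne and gives the (Z)-iodoalkene; iodoalkynes are reduced faster than 1,1-disubstituted alkenes, so the C5 methylene should survive with limited reagent.

Step 8
Reactants: 12 tert-butyl({(1Z,3R,4R)-5-[(1,3-dioxolan-2-yl)methyl]-1-iodo-4-methylhexa-1,5-dien-3-yl}oxy)dimethylsilane; 13 methyl propiolate
Product: 14 methyl (4Z,6S,7R)-6-{[tert-butyl(dimethyl)silyl]oxy}-8-[(1,3-dioxolan-2-yl)methyl]-7-methylnona-4,8-dien-2-ynoate
Conditions: PdCl2(PPh3)2 (5 mol%), CuI (10 mol%), K2CO3, THF, rt → 40 °C; 13 added slowly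
Reagents that add atoms: none
Why: Sonogashira coupling of a (Z)-alkenyl iodide proceeds with retention of the alkene geometry; the inorganic base and slow addition keep the propiolate from amine addition and oligomerisation.

Step 9
Reactants: 14 methyl (4Z,6S,7R)-6-{[tert-butyl(dimethyl)silyl]oxy}-8-[(1,3-dioxolan-2-yl)methyl]-7-methylnona-4,8-dien-2-ynoate
Product: 15 methyl (2Z)-2-[(4S,5R,6R)-4-{[tert-butyl(dimethyl)silyl]oxy}-6-[(1,3-dioxolan-2-yl)methyl]-5,6-dimethylcyclohex-2-en-1-ylidene]acetate
Conditions: Fe(acac)3 (0.3 equiv), PhSiH3 (2.5 equiv), EtOH/ethylene glycol (5:1), 0.01 M, 60 °C, argon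
Reagents that add atoms: none
Why: Fe(acac)3 and PhSiH3 in ethanol generate an iron hydride that transfers a hydrogen atom to the terminal CH2 of the electron-rich 1,1-disubstituted alkene (Markovnikov), creating the C5 methyl group and a nucleophilic tertiary C5 radical. This radical adds to C10, the β-carbon of the alkynoate, and closes ring A in the 6-exo-dig mode; the (Z)-C1=C2 alkene holds C5 and C10 together and no smaller ring is within reach. The resulting α-ester vinyl radical at C9 is reduced by divalent iron and protonated by ethanol (or takes a hydrogen atom) on the side of C1–H, away from the new quaternary centre, so the ester ends up syn to C5 in the (Z)-enoate that ring B needs. The closest known reaction type is the iron-hydride hydrogen-atom-transfer reductive olefin coupling in its intramolecular, Giese-type form, which is established for quaternary centres. The new stereocentre C5 is controlled by C3 and C4 through a chair-like transition state: the C4 methyl avoids eclipsing a substituent of the planar radical and sits pseudo-equatorial, which places the C3 silyloxy group pseudo-axial, and the C5 position syn-axial to that silyloxy group is taken by methyl, the smaller radical substituent, while the dioxolanylmethyl arm points outwards. The alternative chair with an axial C4 methyl also prefers methyl, not the arm, next to the C4 methyl, so both arrangements lead to the C5 methyl cis to the C4 methyl and O3. The step needs hydrogen-atom transfer to the isolated alkene in preference to the conjugated enynoate, which the electron-poor character of the latter should secure, and it must be stopped before the dienoate of 15 is reduced, which limited silane and high dilution should allow.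

Step 10
Reactants: 15 methyl (2Z)-2-[(4S,5R,6R)-4-{[tert-butyl(dimethyl)silyl]oxy}-6-[(1,3-dioxolan-2-yl)methyl]-5,6-dimethylcyclohex-2-en-1-ylidene]acetate
Product: 16 methyl (2Z)-2-[(4S,5R,6R)-4-{[tert-butyl(dimethyl)silyl]oxy}-5,6-dimethyl-6-(2-oxoethyl)cyclohex-2-en-1-ylidene]acetate
Conditions: PPTS (0.2 equiv), acetone/H2O (9:1), 55 °C
Reagents that add atoms: water, O
Why: Acid-catalysed acetal hydrolysis, done while C8 is still an ester because the (Z)-dienoate is stable to acid and to Z/E drift whereas the later dienol and dienal are not; the secondary TBS ether tolerates PPTS.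

Step 11
Reactants: 16 methyl (2Z)-2-[(4S,5R,6R)-4-{[tert-butyl(dimethyl)silyl]oxy}-5,6-dimethyl-6-(2-oxoethyl)cyclohex-2-en-1-ylidene]acetate
Product: 17 (2Z)-2-[(4S,5R,6R)-4-{[tert-butyl(dimethyl)silyl]oxy}-6-(2-hydroxyethyl)-5,6-dimethylcyclohex-2-en-1-ylidene]ethan-1-ol
Conditions: i-Bu2AlH (5 equiv), CH2Cl2, −78 → −20 °C; aq. potassium sodium tartrate
Reagents that add atoms: none
Why: Aluminium hydride reduction of the ester (1,2-reduction, no conjugate reduction) and of the aldehyde to the two primary alcohols, so that both termini reach the aldehyde level together in the next step.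

Step 12
Reactants: 17 (2Z)-2-[(4S,5R,6R)-4-{[tert-butyl(dimethyl)silyl]oxy}-6-(2-hydroxyethyl)-5,6-dimethylcyclohex-2-en-1-ylidene]ethan-1-ol
Product: 18 (2Z)-2-[(4S,5R,6R)-4-{[tert-butyl(dimethyl)silyl]oxy}-5,6-dimethyl-6-(2-oxoethyl)cyclohex-2-en-1-ylidene]acetaldehyde
Conditions: Dess–Martin periodinane (3 equiv), NaHCO3, CH2Cl2, 0 °C → rt; used at once
Reagents that add atoms: none
Why: Dess–Martin oxidation of the allylic and the saturated primary alcohol under buffered, non-acidic conditions, chosen to keep the (Z)-dienal from isomerising.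

Step 13
Reactants: 18 (2Z)-2-[(4S,5R,6R)-4-{[tert-butyl(dimethyl)silyl]oxy}-5,6-dimethyl-6-(2-oxoethyl)cyclohex-2-en-1-ylidene]acetaldehyde
Product: 19 (4aR,5R,6S)-6-{[tert-butyl(dimethyl)silyl]oxy}-4a,5-dimethyl-2,3,4,4a,5,6-hexahydronaphthalene-2,3-diol (diastereomers at the two carbinol carbons)
Conditions: SmI2 (2.5 equiv), THF, −78 °C, slow addition of 18 (0.005 M); H2O quench
Reagents that add atoms: none
Why: Samarium diiodide pinacol cyclisation: the dienal accepts an electron first and its ketyl adds to the samarium-bound C7 aldehyde, closing the six-membered ring B through C7–C8. The diol configuration is irrelevant, and the poor leaving-group ability of the C3 silyloxy group guards against vinylogous reductive elimination.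

Step 14
Reactants: 19 (4aR,5R,6S)-6-{[tert-butyl(dimethyl)silyl]oxy}-4a,5-dimethyl-2,3,4,4a,5,6-hexahydronaphthalene-2,3-diol
Product: 21 (4aS,5R,6S)-6-{[tert-butyl(dimethyl)silyl]oxy}-3-hydroxy-4a,5-dimethyl-5,6-dihydronaphthalen-2(4aH)-one, via diketone 20 (not isolated)
Conditions: (COCl)2 (5 equiv), DMSO (10 equiv), CH2Cl2, −78 °C; Et3N (15 equiv), −78 → 0 °C
Reagents that add atoms: none
Why: Swern oxidation takes a 1,2-diol to the α-diketone 20 without C–C cleavage; 20 enolises toward C6, its only position with α-hydrogens, to the cross-conjugated diosphenol 21.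

Step 15
Reactants: 21 (4aS,5R,6S)-6-{[tert-butyl(dimethyl)silyl]oxy}-3-hydroxy-4a,5-dimethyl-5,6-dihydronaphthalen-2(4aH)-one
Product: 22 (4aS,5R,6S)-6-{[tert-butyl(dimethyl)silyl]oxy}-3-(methoxymethoxy)-4a,5-dimethyl-5,6-dihydronaphthalen-2(4aH)-one
Conditions: MOMCl (1.5 equiv), i-Pr2NEt (2 equiv), CH2Cl2, 0 °C
Reagents that add atoms: chloromethyl methyl ether, COCCl
Why: O-Alkylation of the acidic enol with a hindered amine base; the methoxymethyl ether blocks the enol oxygen during the acylation and withstands fluoride.

Step 16
Reactants: 22 (4aS,5R,6S)-6-{[tert-butyl(dimethyl)silyl]oxy}-3-(methoxymethoxy)-4a,5-dimethyl-5,6-dihydronaphthalen-2(4aH)-one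
Product: 23 (4aS,5R,6S)-6-hydroxy-3-(methoxymethoxy)-4a,5-dimethyl-5,6-dihydronaphthalen-2(4aH)-one
Conditions: HF·pyridine, pyridine, THF, 0 °C → rt
Reagents that add atoms: none
Why: Fluoride cleavage of the secondary silyl ether under buffered, non-basic conditions, which spares the methoxymethyl enol ether and avoids deprotonation at the vinylogously acidic C3–H.

Step 17
Reactants: 24 (4R)-4-benzyl-1,3-oxazolidin-2-one; 25 butanoyl chloride
Product: 26 (4R)-4-benzyl-3-butanoyl-1,3-oxazolidin-2-one
Conditions: Et3N, DMAP (10 mol%), CH2Cl2, 0 °C → rt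
Reagents that add atoms: none
Why: N-Acylation of the oxazolidinone by the acid chloride under nucleophilic catalysis.

Step 18
Reactants: 26 (4R)-4-benzyl-3-butanoyl-1,3-oxazolidin-2-one
Product: 28 (4R)-4-benzyl-3-[(2S)-2-(hydroxymethyl)butanoyl]-1,3-oxazolidin-2-one, via titanium enolate 27 (not isolated)
Conditions: TiCl4 (1.05 equiv), i-Pr2NEt (1.1 equiv), CH2Cl2, 0 °C; then 1,3,5-trioxane (1.2 equiv), TiCl4 (1.05 equiv), 0 °C; aq. NH4Cl
Reagents that add atoms: 1,3,5-trioxane, C1OCOCO1
Why: Evans hydroxymethylation: the chelated (Z)-titanium enolate 27 is attacked by titanium-activated formaldehyde on the face opposite the benzyl group, which sets the (2S) centre that becomes C6′ (R).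

Step 19
Reactants: 28 (4R)-4-benzyl-3-[(2S)-2-(hydroxymethyl)butanoyl]-1,3-oxazolidin-2-one
Product: 29 (4R)-4-benzyl-3-[(2S)-2-({[tert-butyl(dimethyl)silyl]oxy}methyl)butanoyl]-1,3-oxazolidin-2-one
Conditions: TBSCl, imidazole, DMF, rt
Reagents that add atoms: tert-butyldimethylsilyl chloride, CC(C)(C)[Si](C)(C)Cl
Why: Silyl ether formation at the primary alcohol; protection before removal of the auxiliary keeps the two CH2O arms different and so keeps the stereocentre.

Step 20
Reactants: 29 (4R)-4-benzyl-3-[(2S)-2-({[tert-butyl(dimethyl)silyl]oxy}methyl)butanoyl]-1,3-oxazolidin-2-one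
Product: 30 (2R)-2-({[tert-butyl(dimethyl)silyl]oxy}methyl)butan-1-ol
Conditions: LiBH4, Et2O, H2O (1.1 equiv), 0 °C
Reagents that add atoms: none
Why: Reductive removal of the auxiliary by hydride attack at the exocyclic imide carbonyl; the stereocentre is not enolised and the auxiliary is recovered.

Step 21
Reactants: 30 (2R)-2-({[tert-butyl(dimethyl)silyl]oxy}methyl)butan-1-ol
Product: 31 (2S)-2-({[tert-butyl(dimethyl)silyl]oxy}methyl)butanal
Conditions: Dess–Martin periodinane, NaHCO3, CH2Cl2, 0 °C; used crude
Reagents that add atoms: none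
Why: Buffered Dess–Martin oxidation to the α-branched aldehyde, used at once to avoid epimerisation and β-elimination of the silyloxy group.

Step 22
Reactants: 31 (2S)-2-({[tert-butyl(dimethyl)silyl]oxy}methyl)butanal; 32 triethyl 4-phosphonocrotonate
Product: 34 ethyl (2E,4E,6R)-6-({[tert-butyl(dimethyl)silyl]oxy}methyl)octa-2,4-dienoate, via lithiated phosphonate 33 (not isolated)
Conditions: LiN(SiMe3)2, THF, −78 °C (32); then 31, −78 → 0 °C
Reagents that add atoms: none
Why: Vinylogous Horner–Wadsworth–Emmons reaction of the preformed stabilised anion 33 gives the (2E,4E)-dienoate; the weakly basic anion at low temperature protects the α-stereocentre.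

Step 23
Reactants: 34 ethyl (2E,4E,6R)-6-({[tert-butyl(dimethyl)silyl]oxy}methyl)octa-2,4-dienoate
Product: 35 (2E,4E,6R)-6-({[tert-butyl(dimethyl)silyl]oxy}methyl)octa-2,4-dienoic acid
Conditions: LiOH·H2O, THF/MeOH/H2O (3:1:1), rt; then 1 M HCl to pH 4
Reagents that add atoms: lithium hydroxide, [Li+].[OH-]
Why: Saponification of the ethyl ester; the primary silyl ether survives hydroxide and brief mild acidification, and C6′ is not acidic enough to epimerise.

Step 24
Reactants: 23 (4aS,5R,6S)-6-hydroxy-3-(methoxymethoxy)-4a,5-dimethyl-5,6-dihydronaphthalen-2(4aH)-one; 35 (2E,4E,6R)-6-({[tert-butyl(dimethyl)silyl]oxy}methyl)octa-2,4-dienoic acid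
Product: 37 (4aS,5R,6S)-3-(methoxymethoxy)-4a,5-dimethyl-2-oxo-2,4a,5,6-tetrahydronaphthalen-6-yl (2E,4E,6R)-6-({[tert-butyl(dimethyl)silyl]oxy}methyl)octa-2,4-dienoate, via mixed anhydride 36 (not isolated)
Conditions: 35, 2,4,6-trichlorobenzoyl chloride, Et3N, toluene, rt; then 23, DMAP, toluene, rt → 40 °C
Reagents that add atoms: none
Why: Yamaguchi esterification: DMAP attacks the mixed anhydride 36 at the dienoyl carbonyl and the acylpyridinium acylates the hindered secondary allylic C3–OH, the only free hydroxyl of 23. The C3–O bond is not broken, so C3 keeps its configuration; the base is kept mild because C3–H is vinylogously acidic.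

Step 25
Reactants: 37 (4aS,5R,6S)-3-(methoxymethoxy)-4a,5-dimethyl-2-oxo-2,4a,5,6-tetrahydronaphthalen-6-yl (2E,4E,6R)-6-({[tert-butyl(dimethyl)silyl]oxy}methyl)octa-2,4-dienoate
Product: 38 septeremophilane E
Conditions: 3 M aq. HCl/THF (1:4), rt
Reagents that add atoms: none
Why: Acid hydrolysis cleaves the methoxymethyl enol ether and the primary silyl ether in one operation; ionisation at C3 is not expected because a C3 cation would be conjugated with the electron-poor trienone.

## Compound list

1 | (S)-but-3-yn-2-ol | C#C[C@H](C)O | starting material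
2 | (S)-but-3-yn-2-yl methanesulfonate | C#C[C@H](C)OS(C)(=O)=O | intermediate
3 | 3-(trimethylsilyl)propynal | C[Si](C)(C)C#CC=O | starting material
4 | (aR)-buta-1,2-dien-1-yl(ethyl)zinc, the allenylzinc formed in the flask | [H]C(C)=[C@@]=C([H])[Zn]CC | intermediate
5 | (3R,4R)-4-methyl-1-(trimethylsilyl)hexa-1,5-diyn-3-ol | C#C[C@@H](C)[C@@H](O)C#C[Si](C)(C)C | intermediate
6 | tert-butyl(dimethyl){[(3R,4R)-4-methyl-1-(trimethylsilyl)hexa-1,5-diyn-3-yl]oxy}silane | C#C[C@@H](C)[C@@H](O[Si](C)(C)C(C)(C)C)C#C[Si](C)(C)C | intermediate
7 | 9-{(1Z,3S,4R)-4-[tert-butyl(dimethyl)silyl]oxy-2-iodo-3-methyl-6-(trimethylsilyl)hex-1-en-5-yn-1-yl}-9-borabicyclo[3.3.1]nonane, formed in the flask | I/C(=C\B1C2CCCC1CCC2)[C@@H](C)[C@@H](O[Si](C)(C)C(C)(C)C)C#C[Si](C)(C)C | intermediate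
8 | tert-butyl{[(3R,4S)-5-iodo-4-methyl-1-(trimethylsilyl)hex-5-en-1-yn-3-yl]oxy}dimethylsilane | C=C(I)[C@@H](C)[C@@H](O[Si](C)(C)C(C)(C)C)C#C[Si](C)(C)C | intermediate
9 | (1,3-dioxolan-2-ylmethyl)zinc bromide | Br[Zn]CC1OCCO1 | starting material
10 | tert-butyl({(3R,4R)-5-[(1,3-dioxolan-2-yl)methyl]-4-methyl-1-(trimethylsilyl)hex-5-en-1-yn-3-yl}oxy)dimethylsilane | C=C(CC1OCCO1)[C@@H](C)[C@@H](O[Si](C)(C)C(C)(C)C)C#C[Si](C)(C)C | intermediate
11 | tert-butyl({(3R,4R)-5-[(1,3-dioxolan-2-yl)methyl]-1-iodo-4-methylhex-5-en-1-yn-3-yl}oxy)dimethylsilane | C=C(CC1OCCO1)[C@@H](C)[C@@H](O[Si](C)(C)C(C)(C)C)C#CI | intermediate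
12 | tert-butyl({(1Z,3R,4R)-5-[(1,3-dioxolan-2-yl)methyl]-1-iodo-4-methylhexa-1,5-dien-3-yl}oxy)dimethylsilane | C=C(CC1OCCO1)[C@@H](C)[C@@H](O[Si](C)(C)C(C)(C)C)/C=C\I | intermediate
13 | methyl propiolate | C#CC(=O)OC | starting material
14 | methyl (4Z,6S,7R)-6-{[tert-butyl(dimethyl)silyl]oxy}-8-[(1,3-dioxolan-2-yl)methyl]-7-methylnona-4,8-dien-2-ynoate | C=C(CC1OCCO1)[C@@H](C)[C@@H](O[Si](C)(C)C(C)(C)C)/C=C\C#CC(=O)OC | intermediate
15 | methyl (2Z)-2-[(4S,5R,6R)-4-{[tert-butyl(dimethyl)silyl]oxy}-6-[(1,3-dioxolan-2-yl)methyl]-5,6-dimethylcyclohex-2-en-1-ylidene]acetate | CC(C)(C)[Si](C)(C)O[C@H]1C=C/C(=C/C(=O)OC)[C@](C)(CC2OCCO2)[C@H]1C | intermediate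
16 | methyl (2Z)-2-[(4S,5R,6R)-4-{[tert-butyl(dimethyl)silyl]oxy}-5,6-dimethyl-6-(2-oxoethyl)cyclohex-2-en-1-ylidene]acetate | CC(C)(C)[Si](C)(C)O[C@H]1C=C/C(=C/C(=O)OC)[C@](C)(CC=O)[C@H]1C | intermediate
17 | (2Z)-2-[(4S,5R,6R)-4-{[tert-butyl(dimethyl)silyl]oxy}-6-(2-hydroxyethyl)-5,6-dimethylcyclohex-2-en-1-ylidene]ethan-1-ol | CC(C)(C)[Si](C)(C)O[C@H]1C=C/C(=C/CO)[C@](C)(CCO)[C@H]1C | intermediate
18 | (2Z)-2-[(4S,5R,6R)-4-{[tert-butyl(dimethyl)silyl]oxy}-5,6-dimethyl-6-(2-oxoethyl)cyclohex-2-en-1-ylidene]acetaldehyde | CC(C)(C)[Si](C)(C)O[C@H]1C=C/C(=C/C=O)[C@](C)(CC=O)[C@H]1C | intermediate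
19 | (4aR,5R,6S)-6-{[tert-butyl(dimethyl)silyl]oxy}-4a,5-dimethyl-2,3,4,4a,5,6-hexahydronaphthalene-2,3-diol, configuration at C2 and C3 (C8 and C7 of the core) not controlled | CC(C)(C)[Si](C)(C)O[C@H]1C=CC2=CC(O)C(O)C[C@]2(C)[C@H]1C | intermediate
20 | (4aR,5R,6S)-6-{[tert-butyl(dimethyl)silyl]oxy}-4a,5-dimethyl-4,4a,5,6-tetrahydronaphthalene-2,3-dione, formed in the flask | CC(C)(C)[Si](C)(C)O[C@H]1C=CC2=CC(=O)C(=O)C[C@]2(C)[C@H]1C | intermediate
21 | (4aS,5R,6S)-6-{[tert-butyl(dimethyl)silyl]oxy}-3-hydroxy-4a,5-dimethyl-5,6-dihydronaphthalen-2(4aH)-one | CC(C)(C)[Si](C)(C)O[C@H]1C=CC2=CC(=O)C(O)=C[C@]2(C)[C@H]1C | intermediate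
22 | (4aS,5R,6S)-6-{[tert-butyl(dimethyl)silyl]oxy}-3-(methoxymethoxy)-4a,5-dimethyl-5,6-dihydronaphthalen-2(4aH)-one | CC(C)(C)[Si](C)(C)O[C@H]1C=CC2=CC(=O)C(OCOC)=C[C@]2(C)[C@H]1C | intermediate
23 | (4aS,5R,6S)-6-hydroxy-3-(methoxymethoxy)-4a,5-dimethyl-5,6-dihydronaphthalen-2(4aH)-one | O[C@H]1C=CC2=CC(=O)C(OCOC)=C[C@]2(C)[C@H]1C | intermediate
24 | (4R)-4-benzyl-1,3-oxazolidin-2-one | O=C1N[C@H](Cc2ccccc2)CO1 | starting material
25 | butanoyl chloride | CCCC(Cl)=O | starting material
26 | (4R)-4-benzyl-3-butanoyl-1,3-oxazolidin-2-one | CCCC(=O)N1[C@H](Cc2ccccc2)COC1=O | intermediate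
27 | trichlorotitanium (Z)-enolate of 26, formed in the flask | CC/C=C(\O[Ti](Cl)(Cl)Cl)N1[C@H](Cc2ccccc2)COC1=O | intermediate
28 | (4R)-4-benzyl-3-[(2S)-2-(hydroxymethyl)butanoyl]-1,3-oxazolidin-2-one | CC[C@@H](CO)C(=O)N1[C@H](Cc2ccccc2)COC1=O | intermediate
29 | (4R)-4-benzyl-3-[(2S)-2-({[tert-butyl(dimethyl)silyl]oxy}methyl)butanoyl]-1,3-oxazolidin-2-one | CC[C@@H](CO[Si](C)(C)C(C)(C)C)C(=O)N1[C@H](Cc2ccccc2)COC1=O | intermediate
30 | (2R)-2-({[tert-butyl(dimethyl)silyl]oxy}methyl)butan-1-ol | CC[C@@H](CO[Si](C)(C)C(C)(C)C)CO | intermediate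
31 | (2S)-2-({[tert-butyl(dimethyl)silyl]oxy}methyl)butanal | CC[C@@H](CO[Si](C)(C)C(C)(C)C)C=O | intermediate
32 | triethyl 4-phosphonocrotonate, ethyl (2E)-4-(diethoxyphosphoryl)but-2-enoate | CCOC(=O)/C=C/CP(=O)(OCC)OCC | starting material
33 | lithium salt of the C4 carbanion of 32, formed in the flask | [Li+].CCOC(=O)/C=C/[CH-]P(=O)(OCC)OCC | intermediate
34 | ethyl (2E,4E,6R)-6-({[tert-butyl(dimethyl)silyl]oxy}methyl)octa-2,4-dienoate | CC[C@H](/C=C/C=C/C(=O)OCC)CO[Si](C)(C)C(C)(C)C | intermediate
35 | (2E,4E,6R)-6-({[tert-butyl(dimethyl)silyl]oxy}methyl)octa-2,4-dienoic acid | CC[C@H](/C=C/C=C/C(=O)O)CO[Si](C)(C)C(C)(C)C | intermediate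
36 | mixed anhydride of 35 with 2,4,6-trichlorobenzoic acid, formed in the flask | CC[C@H](/C=C/C=C/C(=O)OC(=O)c1c(Cl)cc(Cl)cc1Cl)CO[Si](C)(C)C(C)(C)C | intermediate
37 | (4aS,5R,6S)-3-(methoxymethoxy)-4a,5-dimethyl-2-oxo-2,4a,5,6-tetrahydronaphthalen-6-yl (2E,4E,6R)-6-({[tert-butyl(dimethyl)silyl]oxy}methyl)octa-2,4-dienoate | CC[C@H](/C=C/C=C/C(=O)O[C@H]1C=CC2=CC(=O)C(OCOC)=C[C@]2(C)[C@H]1C)CO[Si](C)(C)C(C)(C)C | intermediate
38 | septeremophilane E, (4aS,5R,6S)-3-hydroxy-4a,5-dimethyl-2-oxo-2,4a,5,6-tetrahydronaphthalen-6-yl (2E,4E,6R)-6-(hydroxymethyl)octa-2,4-dienoate | CC[C@H](/C=C/C=C/C(=O)O[C@H]1C=CC2=CC(=O)C(O)=C[C@]2(C)[C@H]1C)CO | target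

## Step count and least certain steps

Total: 25 steps. Longest linear sequence: 18 steps (steps 1–16, 24 and 25, from 1). The acid 35 takes 7 steps (17–23) and joins at step 24.

Step 9 (key step). What may go wrong: hydrogen-atom transfer to the conjugated enynoate of 14 or to the dienoate of 15, so that material is lost by over-reduction while the product accumulates under reducing conditions; and only moderate facial selectivity at C5, because methyl and the arm differ little in size. Fallback, setting out from 12 and returning at 15: the same tertiary radical is generated without any metal hydride in the flask. Mukaiyama hydration of the 1,1-disubstituted alkene of 12 (Co(acac)2, PhSiH3, O2, THF/i-PrOH) would give the tertiary alcohol F1. Sonogashira coupling with 13 as in step 8 would give the hydroxy enynoate F2. Acylation with chloro N-phthalimidoyl oxalate (Et3N, DMAP, CH2Cl2) would give the mixed oxalate F3. Visible-light photoredox fragmentation of F3 (Ru(bpy)3(PF6)2, Hantzsch ester, i-Pr2NEt·HBF4, blue light) would then release the C5 radical, which closes ring A onto C10, and the vinyl radical takes hydrogen from the dihydropyridine to give 15. Facial selectivity is unchanged by this fallback; a bulkier C3 silyl group is the lever for it.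

Step 13. What may go wrong: conjugate reduction or dimerisation of the dienal ketyl, or Z to E isomerisation of the enal before the C7–C8 bond forms. Fallback, setting out from 18 and returning at 21: a redox-neutral umpolung closure in place of the reductive one. Carbene catalysis (3-benzyl-5-(2-hydroxyethyl)-4-methylthiazolium chloride, Et3N, THF, 50 °C) would effect an intramolecular crossed benzoin reaction, the Breslow intermediate forming at the unhindered C7 aldehyde and adding to the C8 carbonyl, to give the acyloin F4. Dess–Martin oxidation of F4 would give 20 and, by enolisation, 21.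

Step 8. What may go wrong: base-induced oligomerisation of methyl propiolate and copper-mediated homocoupling outrunning the cross-coupling. Fallback, setting out from 12 and returning at 14: the ester is introduced after the C–C coupling. Sonogashira coupling of 12 with ethynyltrimethylsilane (PdCl2(PPh3)2, CuI, Et3N) would give the silyl enyne F5, K2CO3 in MeOH the terminal enyne F6, and deprotonation with LiN(SiMe3)2 at −78 °C followed by ClCO2Me would give 14.

Step 5. What may go wrong: β-hydride or β-alkoxide elimination from the alkylpalladium intermediate (the acetal carbon is β to the metal), leading to reduction of 8 in place of coupling. Fallback, setting out from 8 and returning at 10: the arm is brought in at the ester level. Negishi coupling of 8 with the Reformatsky reagent BrZnCH2CO2Et (Pd(PPh3)4, THF) would give the β,γ-unsaturated ester F7. i-Bu2AlH (1.1 equiv, CH2Cl2, −78 °C) would give the aldehyde F8. Immediate acetalisation with 1,2-bis(trimethylsilyloxy)ethane and catalytic TMSOTf at −78 °C, before the alkene can move into conjugation, would give 10.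

Step 2. What may go wrong: erosion of anti selectivity, because the alkynyl group of 3 is the smallest possible aldehyde substituent, and competing ethyl transfer from Et2Zn to 3. Fallback, setting out from 2 and 3 and returning at 5: C3 of the unwanted diastereomer is set by substitution with inversion. The syn alcohol F9 that accompanies 5 is separated and submitted to a Mitsunobu reaction with benzoic acid (PPh3, diisopropyl azodicarboxylate, THF) to give the inverted benzoate F10. Reductive cleavage with i-Bu2AlH at −78 °C, which leaves the alkynylsilane intact, would give 5.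

## Further compounds

F1 | step 9 | (3S,4R,5Z)-4-{[tert-butyl(dimethyl)silyl]oxy}-2-[(1,3-dioxolan-2-yl)methyl]-6-iodo-3-methylhex-5-en-2-ol, both C2 epimers | CC(O)(CC1OCCO1)[C@@H](C)[C@@H](O[Si](C)(C)C(C)(C)C)/C=C\I
F2 | step 9 | methyl (4Z,6S,7S)-6-{[tert-butyl(dimethyl)silyl]oxy}-8-[(1,3-dioxolan-2-yl)methyl]-8-hydroxy-7-methylnon-4-en-2-ynoate, both C8 epimers | CC(O)(CC1OCCO1)[C@@H](C)[C@@H](O[Si](C)(C)C(C)(C)C)/C=C\C#CC(=O)OC
F3 | step 9 | N-phthalimidoyl oxalate of the tertiary alcohol F2 | CC(OC(=O)C(=O)ON1C(=O)c2ccccc2C1=O)(CC1OCCO1)[C@@H](C)[C@@H](O[Si](C)(C)C(C)(C)C)/C=C\C#CC(=O)OC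
F4 | step 13 | (4aR,5R,6S)-6-{[tert-butyl(dimethyl)silyl]oxy}-2-hydroxy-4a,5-dimethyl-4,4a,5,6-tetrahydronaphthalen-3(2H)-one, C2 epimers | CC(C)(C)[Si](C)(C)O[C@H]1C=CC2=CC(O)C(=O)C[C@]2(C)[C@H]1C
F5 | step 8 | tert-butyl({(3Z,5S,6R)-7-[(1,3-dioxolan-2-yl)methyl]-6-methyl-1-(trimethylsilyl)octa-3,7-dien-1-yn-5-yl}oxy)dimethylsilane | C=C(CC1OCCO1)[C@@H](C)[C@@H](O[Si](C)(C)C(C)(C)C)/C=C\C#C[Si](C)(C)C
F6 | step 8 | tert-butyl({(3Z,5S,6R)-7-[(1,3-dioxolan-2-yl)methyl]-6-methylocta-3,7-dien-1-yn-5-yl}oxy)dimethylsilane | C=C(CC1OCCO1)[C@@H](C)[C@@H](O[Si](C)(C)C(C)(C)C)/C=C\C#C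
F7 | step 5 | ethyl (4R,5R)-5-{[tert-butyl(dimethyl)silyl]oxy}-4-methyl-3-methylidene-7-(trimethylsilyl)hept-6-ynoate | C=C(CC(=O)OCC)[C@@H](C)[C@@H](O[Si](C)(C)C(C)(C)C)C#C[Si](C)(C)C
F8 | step 5 | (4R,5R)-5-{[tert-butyl(dimethyl)silyl]oxy}-4-methyl-3-methylidene-7-(trimethylsilyl)hept-6-ynal | C=C(CC=O)[C@@H](C)[C@@H](O[Si](C)(C)C(C)(C)C)C#C[Si](C)(C)C
F9 | step 2 | (3S,4R)-4-methyl-1-(trimethylsilyl)hexa-1,5-diyn-3-ol | C#C[C@@H](C)[C@H](O)C#C[Si](C)(C)C
F10 | step 2 | (3R,4R)-4-methyl-1-(trimethylsilyl)hexa-1,5-diyn-3-yl benzoate | C#C[C@@H](C)[C@@H](OC(=O)c1ccccc1)C#C[Si](C)(C)C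
A1 | alternative 1 | (aR)-vinylallenyl ketone: 2-[(E)-2-methylbut-2-enyl]-1,3-dithian-2-yl (4E)-5-[tert-butyl(dimethyl)silyl]oxypenta-1,2,4-trienyl ketone | C/C=C(\C)CC1(SCCCS1)C(=O)C([H])=[C@]=C([H])/C=C/O[Si](C)(C)C(C)(C)C
A2 | alternative 1 | bicyclic dienone with C7 dithioketal and C3 silyl ether | CC(C)(C)[Si](C)(C)O[C@H]1C=CC2=CC(=O)C3(SCCCS3)C[C@]2(C)[C@H]1C
A3 | alternative 2 | 2-bromo-6-methoxy-4-methylphenol carrying at C3 a (Z)-3-(4-methoxybenzyloxy)-4-(methanesulfonyloxy)pent-1-enyl chain | COc1cc(C)c(/C=C\[C@H](OCc2ccc(OC)cc2)[C@@H](C)OS(C)(=O)=O)c(Br)c1O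
A4 | alternative 2 | 9-bromo-7-methoxy bicyclic dienone with C3 PMB ether | COc1ccc(CO[C@H]2C=CC3=C(Br)C(=O)C(OC)=C[C@]3(C)[C@H]2C)cc1
A5 | alternative 3 | trimethylsilyl dienol ether of the hydrindenone with five-membered ring B and C3 TBS ether | CC(C)(C)[Si](C)(C)O[C@H]1C=CC2=CC(O[Si](C)(C)C)=C[C@]2(C)[C@H]1C
A6 | alternative 3 | 7-bromo trienone with C3 silyl ether | CC(C)(C)[Si](C)(C)O[C@H]1C=CC2=CC(=O)C(Br)=C[C@]2(C)[C@H]1C
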